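**Strategy.** The route rests on disconnecting the O1–C2 bond of the dihydrobenzofuran. Because C2 is the benzylic carbon of ring D, whose C4′ oxygen sits para to it, oxidation of a C2 methylene precursor gives a para-quinone methide that the C7a hydroxyl of ring A captures, closing the furan ring and setting C2 trans to the C3 aryl group in one operation. The precursor is an (S)-1,1,2-triarylethane: ring A carries the free C7a phenol and a C4 bromide, ring D is a free syringyl phenol, and C3 is set beforehand by hydroxyl-directed asymmetric hydrogenation. Heck coupling at C4 and global demethylation finish the synthesis.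

Key step: step 8

**Remarks and assumptions**
- Numbering is that of 2,3-dihydrobenzofuran. Ring A is its benzo ring, ring B the C3 aryl, ring C the terminal stilbene aryl, ring D the C2 aryl (C1′ on C2, C4′ para).
- The target SMILES corresponds to (2S,3S) with the C2 and C3 aryl groups trans. The open-chain precursor 13 is therefore (S) at C3.
- Ring A is taken from symmetric 5-bromo-1,2,3-trimethoxybenzene. Its only two free positions are equivalent, so the carbon that becomes C3 must sit between the bromine (C4) and the oxygen that becomes O1.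
- The facial sense of the hydrogenation catalyst cannot be derived from the structure alone. The Me-DuPhos enantiomer that gives the (S) centre is meant.
- Compounds 1, 2, 5 and 15 are catalogue compounds.

**Route**

Step 1
Reactants: 1 5-bromo-1,2,3-trimethoxybenzene; 2 3,5-dimethoxybenzoyl chloride
Product: 4 (6-bromo-2-hydroxy-3,4-dimethoxyphenyl)(3,5-dimethoxyphenyl)methanone, via trimethoxy ketone 3 (not isolated)
Conditions: AlCl3 (3 equiv), CH2Cl2, 0 °C to 40 °C
Reagents that add atoms: none
Why: Friedel–Crafts acylation can only occur at the two equivalent free positions of 1 (ortho and para to methoxy, next to bromine), and AlCl3 chelated between the new carbonyl and the flanking methoxy oxygen then cleaves that one ether (chelation-assisted demethylation), freeing the future C7a phenol.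

Step 2
Reactants: 5 syringaldehyde
Product: 6 3,5-dimethoxy-4-[(triisopropylsilyl)oxy]benzaldehyde
Conditions: TIPSCl, imidazole, DMAP (cat.), DMF, rt to 40 °C
Reagents that add atoms: triisopropylsilyl chloride, CC(C)[Si](Cl)(C(C)C)C(C)C
Why: Imidazole-promoted O-silylation of the phenol; the bulky silyl ether masks the ring D hydroxyl through the organomagnesium, acid and hydrogenation steps and is removable with fluoride.

Step 3
Reactants: 6 3,5-dimethoxy-4-[(triisopropylsilyl)oxy]benzaldehyde
Product: 7 {3,5-dimethoxy-4-[(triisopropylsilyl)oxy]phenyl}methanol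
Conditions: NaBH4, MeOH/THF, 0 °C
Reagents that add atoms: none
Why: Hydride reduction of the aryl aldehyde to the benzylic alcohol with NaBH4, which leaves the silyl ether untouched.

Step 4
Reactants: 7 {3,5-dimethoxy-4-[(triisopropylsilyl)oxy]phenyl}methanol
Product: 8 [4-(chloromethyl)-2,6-dimethoxyphenoxy]triisopropylsilane
Conditions: MsCl, Et3N, CH2Cl2, 0 °C to rt
Reagents that add atoms: methanesulfonyl chloride, CS(=O)(=O)Cl
Why: Sulfonylation followed by in situ displacement of the activated, electron-rich benzylic mesylate by chloride (nucleophilic substitution) should give the chloride under non-acidic conditions.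

Step 5
Reactants: 8 [4-(chloromethyl)-2,6-dimethoxyphenoxy]triisopropylsilane; 4 (6-bromo-2-hydroxy-3,4-dimethoxyphenyl)(3,5-dimethoxyphenyl)methanone
Product: 11 3-bromo-2-[(Z)-1-(3,5-dimethoxyphenyl)-2-{3,5-dimethoxy-4-[(triisopropylsilyl)oxy]phenyl}ethenyl]-5,6-dimethoxyphenol, via benzylmagnesium chloride 9 (not isolated), via tertiary carbinol 10 (not isolated)
Conditions: 8 (2.5 equiv), Mg turnings, THF, 0 °C (slow addition); then 4, THF, 0 °C to rt; 1 M HCl work-up; p-TsOH·H2O (5 mol%), toluene, 60 °C
Reagents that add atoms: none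
Why: Grignard formation and 1,2-addition to the non-enolisable diaryl ketone (one equivalent is spent on the phenol), then acid-catalysed E1 dehydration of the doubly benzylic carbinol; reversible protonation at C2 should equilibrate the alkene to the (Z) isomer, in which rings B and D keep a planar trans-stilbene arrangement while the 2,6-disubstituted ring A stands perpendicular.

Step 6
Reactants: 11 3-bromo-2-[(Z)-1-(3,5-dimethoxyphenyl)-2-{3,5-dimethoxy-4-[(triisopropylsilyl)oxy]phenyl}ethenyl]-5,6-dimethoxyphenol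
Product: 12 3-bromo-2-[(1S)-1-(3,5-dimethoxyphenyl)-2-{3,5-dimethoxy-4-[(triisopropylsilyl)oxy]phenyl}ethyl]-5,6-dimethoxyphenol
Conditions: [Rh(cod)2]BF4 (5 mol%), Me-DuPhos (6 mol%, the enantiomer that delivers 12), Et3N (0.5 equiv), H2 (30 bar), MeOH/CH2Cl2, 40 °C
Reagents that add atoms: none
Why: Hydroxyl-directed asymmetric hydrogenation: the ring A phenoxide, held over one alkene face by the perpendicular ring, binds the cationic rhodium bisphosphine complex and H2 is delivered to that face, the chiral ligand selecting the rotamer that gives the (S) centre at C3; the aryl bromide and silyl ether are inert to this catalyst.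

Step 7
Reactants: 12 3-bromo-2-[(1S)-1-(3,5-dimethoxyphenyl)-2-{3,5-dimethoxy-4-[(triisopropylsilyl)oxy]phenyl}ethyl]-5,6-dimethoxyphenol
Product: 13 3-bromo-2-[(1S)-1-(3,5-dimethoxyphenyl)-2-(4-hydroxy-3,5-dimethoxyphenyl)ethyl]-5,6-dimethoxyphenol
Conditions: TBAF (1.2 equiv), AcOH (1.2 equiv), THF, 0 °C
Reagents that add atoms: none
Why: Fluoride-mediated cleavage of the aryl silyl ether (Si–F bond formation), buffered with acetic acid so that no free phenoxide is exposed, liberates the ring D phenol without touching C3.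

Step 8
Reactants: 13 3-bromo-2-[(1S)-1-(3,5-dimethoxyphenyl)-2-(4-hydroxy-3,5-dimethoxyphenyl)ethyl]-5,6-dimethoxyphenol
Product: 14 4-[(2S,3S)-4-bromo-3-(3,5-dimethoxyphenyl)-6,7-dimethoxy-2,3-dihydro-1-benzofuran-2-yl]-2,6-dimethoxyphenol
Conditions: Ag2O (1.2 equiv), CH2Cl2, rt, dark, N2
Reagents that add atoms: none
Why: Two-electron oxidation of the ring D phenol by Ag2O with loss of a C2 proton gives the para-quinone methide whose exocyclic carbon is C2, and the C7a hydroxyl adds to it in an intramolecular 1,6-oxa-conjugate addition while ring D rearomatises. The closest known reaction type is the oxidation of 4-alkyl-2,6-dimethoxyphenols with Ag2O or DDQ to para-quinone methides and their intramolecular capture by phenols to give trans-2,3-dihydrobenzofurans. The furan ring closes in the 5-exo-trig mode, since C2 is attacked inside the new ring while its double bond to C1′ lies outside it. The new C2 centre is controlled by the C3 stereocentre: the oxygen should add so that ring D ends up anti to the C3 aryl group, giving (2S,3S), and this trans isomer is also the more stable one should the addition reverse. The step needs oxidation of ring D in preference to ring A, which the two flanking methoxy groups and the para alkyl group of the syringyl phenol should secure through a lower oxidation potential; an ortho-quinone methide on ring A, which would flatten C3, is further disfavoured by allylic strain against the C4 bromine. Near-stoichiometric oxidant should limit re-oxidation of the product phenol.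

Step 9
Reactants: 14 4-[(2S,3S)-4-bromo-3-(3,5-dimethoxyphenyl)-6,7-dimethoxy-2,3-dihydro-1-benzofuran-2-yl]-2,6-dimethoxyphenol; 15 3,5-dimethoxystyrene
Product: 16 4-[(2S,3S)-3-(3,5-dimethoxyphenyl)-4-[(E)-2-(3,5-dimethoxyphenyl)ethenyl]-6,7-dimethoxy-2,3-dihydro-1-benzofuran-2-yl]-2,6-dimethoxyphenol
Conditions: Pd2(dba)3 (2.5 mol%), [HP(t-Bu)3]BF4 (10 mol%), Cy2NMe (1.5 equiv), 1,4-dioxane, 70 °C
Reagents that add atoms: none
Why: Mizoroki–Heck reaction: oxidative addition of the hindered, electron-rich C4–Br bond to zerovalent palladium bearing bulky P(t-Bu)3, syn insertion of the styrene and syn β-hydride elimination should give the (E)-stilbene, and the mild amine base leaves the phenol and both stereocentres untouched.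

Step 10
Reactants: 16 4-[(2S,3S)-3-(3,5-dimethoxyphenyl)-4-[(E)-2-(3,5-dimethoxyphenyl)ethenyl]-6,7-dimethoxy-2,3-dihydro-1-benzofuran-2-yl]-2,6-dimethoxyphenol
Product: 17 Scirpusin C, 5-[(2S,3S)-3-(3,5-dihydroxyphenyl)-4-[(E)-2-(3,5-dihydroxyphenyl)ethenyl]-6,7-dihydroxy-2,3-dihydro-1-benzofuran-2-yl]benzene-1,2,3-triol
Conditions: BBr3 (16 equiv), CH2Cl2, −78 °C to rt; H2O quench at 0 °C
Reagents that add atoms: none
Why: Lewis-acid ether cleavage: each aryl methyl ether coordinates BBr3 and bromide attacks the methyl group (SN2), hydrolysis then frees all phenols; C3 is not involved and the trans ring is the stable arrangement should the C2–O bond ionise reversibly.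

**Compound list**

1 | 5-bromo-1,2,3-trimethoxybenzene | COc1cc(Br)cc(OC)c1OC | starting material
2 | 3,5-dimethoxybenzoyl chloride | COc1cc(OC)cc(c1)C(Cl)=O | starting material
3 | (6-bromo-2,3,4-trimethoxyphenyl)(3,5-dimethoxyphenyl)methanone | COc1cc(Br)c(C(=O)c2cc(OC)cc(OC)c2)c(OC)c1OC | intermediate (not isolated)
4 | (6-bromo-2-hydroxy-3,4-dimethoxyphenyl)(3,5-dimethoxyphenyl)methanone | COc1cc(Br)c(C(=O)c2cc(OC)cc(OC)c2)c(O)c1OC | intermediate
5 | syringaldehyde (4-hydroxy-3,5-dimethoxybenzaldehyde) | COc1cc(C=O)cc(OC)c1O | starting material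
6 | 3,5-dimethoxy-4-[(triisopropylsilyl)oxy]benzaldehyde | COc1cc(C=O)cc(OC)c1O[Si](C(C)C)(C(C)C)C(C)C | intermediate
7 | {3,5-dimethoxy-4-[(triisopropylsilyl)oxy]phenyl}methanol | COc1cc(CO)cc(OC)c1O[Si](C(C)C)(C(C)C)C(C)C | intermediate
8 | [4-(chloromethyl)-2,6-dimethoxyphenoxy]triisopropylsilane | COc1cc(CCl)cc(OC)c1O[Si](C(C)C)(C(C)C)C(C)C | intermediate
9 | {3,5-dimethoxy-4-[(triisopropylsilyl)oxy]benzyl}magnesium chloride | COc1cc(C[Mg]Cl)cc(OC)c1O[Si](C(C)C)(C(C)C)C(C)C | intermediate (not isolated)
10 | 3-bromo-2-[1-(3,5-dimethoxyphenyl)-2-{3,5-dimethoxy-4-[(triisopropylsilyl)oxy]phenyl}-1-hydroxyethyl]-5,6-dimethoxyphenol (racemic) | COc1cc(Br)c(C(O)(Cc2cc(OC)c(O[Si](C(C)C)(C(C)C)C(C)C)c(OC)c2)c2cc(OC)cc(OC)c2)c(O)c1OC | intermediate (not isolated)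
11 | 3-bromo-2-[(Z)-1-(3,5-dimethoxyphenyl)-2-{3,5-dimethoxy-4-[(triisopropylsilyl)oxy]phenyl}ethenyl]-5,6-dimethoxyphenol | COc1cc(Br)c(/C(=C\c2cc(OC)c(O[Si](C(C)C)(C(C)C)C(C)C)c(OC)c2)c2cc(OC)cc(OC)c2)c(O)c1OC | intermediate
12 | 3-bromo-2-[(1S)-1-(3,5-dimethoxyphenyl)-2-{3,5-dimethoxy-4-[(triisopropylsilyl)oxy]phenyl}ethyl]-5,6-dimethoxyphenol | COc1cc(Br)c([C@H](c2cc(OC)cc(OC)c2)Cc2cc(OC)c(O[Si](C(C)C)(C(C)C)C(C)C)c(OC)c2)c(O)c1OC | intermediate
13 | 3-bromo-2-[(1S)-1-(3,5-dimethoxyphenyl)-2-(4-hydroxy-3,5-dimethoxyphenyl)ethyl]-5,6-dimethoxyphenol | COc1cc(Br)c([C@H](c2cc(OC)cc(OC)c2)Cc2cc(OC)c(O)c(OC)c2)c(O)c1OC | intermediate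
14 | 4-[(2S,3S)-4-bromo-3-(3,5-dimethoxyphenyl)-6,7-dimethoxy-2,3-dihydro-1-benzofuran-2-yl]-2,6-dimethoxyphenol | Brc1cc(OC)c(OC)c2c1[C@H](c1cc(OC)cc(OC)c1)[C@@H](c1cc(OC)c(O)c(OC)c1)O2 | intermediate
15 | 3,5-dimethoxystyrene | C=Cc1cc(OC)cc(OC)c1 | starting material
16 | 4-[(2S,3S)-3-(3,5-dimethoxyphenyl)-4-[(E)-2-(3,5-dimethoxyphenyl)ethenyl]-6,7-dimethoxy-2,3-dihydro-1-benzofuran-2-yl]-2,6-dimethoxyphenol | COc1cc(/C=C/c2cc(OC)c(OC)c3c2[C@H](c2cc(OC)cc(OC)c2)[C@@H](c2cc(OC)c(O)c(OC)c2)O3)cc(OC)c1 | intermediate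
17 | Scirpusin C | Oc1cc(O)cc(/C=C/c2cc(O)c(O)c3c2[C@H](c2cc(O)cc(O)c2)[C@@H](c2cc(O)c(O)c(O)c2)O3)c1 | target

**Step count and risk**

Total steps: 10. Longest linear sequence: 9 steps (syringaldehyde 5 through steps 2 to 10).

The three steps most likely to fail:

1. Step 8 (key step). The cyclised product phenol may be re-oxidised at C2, phenoxyl radicals may couple intermolecularly, or the quinone methide may tautomerise to the C2=C3 stilbene with loss of the C3 configuration. Fallback: oxidation and ring closure are separated. Setting out from 13, DDQ (1.05 equiv) in CH2Cl2/MeOH at 0 °C should intercept the quinone methide with methanol to give the benzylic methyl ether 3-bromo-2-[(1S,2RS)-1-(3,5-dimethoxyphenyl)-2-(4-hydroxy-3,5-dimethoxyphenyl)-2-methoxyethyl]-5,6-dimethoxyphenol F1. Catalytic camphorsulfonic acid in CH2Cl2 should then ionise the C2–OMe bond, and the C7a phenol should close the ring under equilibrating conditions to the trans isomer, rejoining the route at 14.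

2. Step 6. Facial selectivity may be poor or turnover slow at the hindered trisubstituted alkene, and some hydrodebromination is conceivable. Fallback: resolution instead of asymmetric catalysis. Setting out from 11, ionic hydrogenation (Et3SiH, CF3CO2H, CH2Cl2, 0 °C; protonation at C2, hydride capture of the doubly benzylic C3 cation) should give racemic 3-bromo-2-[1-(3,5-dimethoxyphenyl)-2-{3,5-dimethoxy-4-[(triisopropylsilyl)oxy]phenyl}ethyl]-5,6-dimethoxyphenol F2. Preparative supercritical-fluid chromatography on a polysaccharide chiral stationary phase would then separate the enantiomers; the (S) enantiomer is 12, where the route is rejoined.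

3. Step 10. Cleavage of eight ethers may stall, the electron-rich stilbene may undergo hydrobromination or cationic oligomerisation, and the C2–O bond may open under the Lewis acid. Fallback: the ethers are cleaved before the stilbene exists.
   - Setting out from 14, BBr3 in CH2Cl2 should give 5-[(2S,3S)-4-bromo-3-(3,5-dihydroxyphenyl)-6,7-dihydroxy-2,3-dihydro-1-benzofuran-2-yl]benzene-1,2,3-triol F3.
   - Ac2O/pyridine should convert it into (2S,3S)-4-bromo-3-(3,5-diacetoxyphenyl)-2-(3,4,5-triacetoxyphenyl)-2,3-dihydro-1-benzofuran-6,7-diyl diacetate F4.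
   - Heck coupling with purchased 3,5-diacetoxystyrene under the conditions of step 9 should give (2S,3S)-3-(3,5-diacetoxyphenyl)-4-[(E)-2-(3,5-diacetoxyphenyl)ethenyl]-2-(3,4,5-triacetoxyphenyl)-2,3-dihydro-1-benzofuran-6,7-diyl diacetate F5.
   - Transesterification with catalytic K2CO3 in degassed MeOH at 0 °C should then release the polyphenol, rejoining the route at 17.

**Further compounds**

F1 | step 8 | 3-bromo-2-[(1S,2RS)-1-(3,5-dimethoxyphenyl)-2-(4-hydroxy-3,5-dimethoxyphenyl)-2-methoxyethyl]-5,6-dimethoxyphenol | COc1cc(Br)c([C@H](c2cc(OC)cc(OC)c2)C(OC)c2cc(OC)c(O)c(OC)c2)c(O)c1OC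
F2 | step 6 | racemic 3-bromo-2-[1-(3,5-dimethoxyphenyl)-2-{3,5-dimethoxy-4-[(triisopropylsilyl)oxy]phenyl}ethyl]-5,6-dimethoxyphenol | COc1cc(Br)c(C(c2cc(OC)cc(OC)c2)Cc2cc(OC)c(O[Si](C(C)C)(C(C)C)C(C)C)c(OC)c2)c(O)c1OC
F3 | step 10 | 5-[(2S,3S)-4-bromo-3-(3,5-dihydroxyphenyl)-6,7-dihydroxy-2,3-dihydro-1-benzofuran-2-yl]benzene-1,2,3-triol | Brc1cc(O)c(O)c2c1[C@H](c1cc(O)cc(O)c1)[C@@H](c1cc(O)c(O)c(O)c1)O2
F4 | step 10 | (2S,3S)-4-bromo-3-(3,5-diacetoxyphenyl)-2-(3,4,5-triacetoxyphenyl)-2,3-dihydro-1-benzofuran-6,7-diyl diacetate | Brc1cc(OC(C)=O)c(OC(C)=O)c2c1[C@H](c1cc(OC(C)=O)cc(OC(C)=O)c1)[C@@H](c1cc(OC(C)=O)c(OC(C)=O)c(OC(C)=O)c1)O2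
F5 | step 10 | (2S,3S)-3-(3,5-diacetoxyphenyl)-4-[(E)-2-(3,5-diacetoxyphenyl)ethenyl]-2-(3,4,5-triacetoxyphenyl)-2,3-dihydro-1-benzofuran-6,7-diyl diacetate | CC(=O)Oc1cc(OC(C)=O)cc(/C=C/c2cc(OC(C)=O)c(OC(C)=O)c3c2[C@H](c2cc(OC(C)=O)cc(OC(C)=O)c2)[C@@H](c2cc(OC(C)=O)c(OC(C)=O)c(OC(C)=O)c2)O3)c1
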